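**Retrosynthetic overview**
- Last events: α-acetoxylation of a ring-A silyl enol ether (C-2 acetate, C-3 ketone), preceded by Mitsunobu formation of the C-11–O aryl ether from a sesquiterpenoid alcohol and the coumarin phenol.
- Ring B: made from a cyclopentanone by a one-carbon ring expansion (carbenoid 1,2-shift of the quaternary carbon). The enolate released is hydroxymethylated (C-9, C-11) and C-8 is then methylenated.
- Ring A: built earlier onto a methylcyclopentenone by an enantioselective stepwise Michael–Michael annulation with a silyloxydiene. This sets the cis ring fusion (C-5, C-10) and leaves C-3 masked as the C-2/C-3 silyl enol ether.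
- Coumarin: made separately from a dihydroxybenzene (formylation, dibromination, methoxylation), pyranone ring closed last.
- Ring order: five-membered ring (bought) → ring A → ring B (by expansion of the five-membered ring); coumarin rings independently.

Assumption: the target is taken exactly as written, (1S,4aS,7R,8aS), a cis-fused decalin with H-5, CH3-10 and C-11 on one face and the acetate on the other (drimane numbering in the comments); the sense of induction of the new catalyst in step 2 is assumed, and its antipode is used if it proves opposite.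

**Step 1**
Reactants: 1 4-methylpent-1-en-3-one
Product: 2 tert-butyl(dimethyl)[(4-methylpenta-1,3-dien-3-yl)oxy]silane
Conditions: TBSOTf, Et3N, CH2Cl2, 0 °C
Reagents that add atoms: tert-butyldimethylsilyl trifluoromethanesulfonate, CC(C)(C)[Si](C)(C)OS(=O)(=O)C(F)(F)F
Why: Soft enolisation and O-silylation (silyl dienol ether formation) at the only enolisable position, the isopropyl CH, gives the cross-conjugated 2-silyloxydiene.

**Step 2**
Reactants: 2 tert-butyl(dimethyl)[(4-methylpenta-1,3-dien-3-yl)oxy]silane; 3 2-methylcyclopent-2-en-1-one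
Product: 5 (3aR,7aS)-5-{[tert-butyl(dimethyl)silyl]oxy}-4,4,7a-trimethyl-2,3,3a,4,7,7a-hexahydro-1H-inden-1-one, via monocyclic Michael adduct 4 (not isolated)
Conditions: (S,S)-imidodiphosphorimidate Brønsted acid built from two 3,3'-bis[3,5-bis(trifluoromethyl)phenyl]-(S)-1,1'-bi-2-naphthol units with two N-trifluoromethanesulfonyl groups (5 mol%), toluene, −40 °C; then Et3N
Reagents that add atoms: none
Why: Proposed new method: the chiral acid is silylated by 2 to a silylium/chiral-anion pair that O-silylates enone 3; the tetrasubstituted enol-ether carbon of 2 then adds to the β-carbon inside the confined anion (Mukaiyama–Michael, sets C-3a), the cyclopentenyl silyl ether 4 closes onto the silyl-activated vinyl ketone (intramolecular Mukaiyama–Michael, 6-endo) on the face that carries the tether, which forces the cis fusion and fixes the quaternary C-7a, and silyl release turns the catalyst over; the closest known chemistry is the racemic stepwise formal Diels–Alder reaction of hindered 2-silyloxydienes with 2-methylcycloalkenones under mixed aluminium Lewis acids, together with silylium/imidodiphosphorimidate-catalysed asymmetric Mukaiyama–Michael and Diels–Alder reactions of simpler enones.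

**Step 3**
Reactants: 5 (3aR,7aS)-5-{[tert-butyl(dimethyl)silyl]oxy}-4,4,7a-trimethyl-2,3,3a,4,7,7a-hexahydro-1H-inden-1-one
Product: 6 (3aR,7aS)-5-{[tert-butyl(dimethyl)silyl]oxy}-1-(dibromomethyl)-4,4,7a-trimethyl-2,3,3a,4,7,7a-hexahydro-1H-inden-1-ol (both C-1 epimers)
Conditions: CH2Br2, lithium 2,2,6,6-tetramethylpiperidide (LiTMP) added to the mixture, THF, −78 °C; NH4Cl
Reagents that add atoms: dibromomethane, BrCBr
Why: 1,2-Addition of dibromomethyllithium (carbenoid generated in the presence of the ketone) to the only carbonyl; the silyl enol ether is inert, and the new carbinol configuration does not matter because this carbon becomes the ring-B carbonyl.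

**Step 4**
Reactants: 6 (3aR,7aS)-5-{[tert-butyl(dimethyl)silyl]oxy}-1-(dibromomethyl)-4,4,7a-trimethyl-2,3,3a,4,7,7a-hexahydro-1H-inden-1-ol
Product: 10 (1S,4aS,8aS)-6-{[tert-butyl(dimethyl)silyl]oxy}-5,5,8a-trimethyl-1-{[(trimethylsilyl)oxy]methyl}-3,4,4a,5,8,8a-hexahydronaphthalen-2(1H)-one, via lithium bromocarbenoid alkoxide 7 (not isolated), via ring-expanded lithium enolate 8 (not isolated), via lithium aldolate 9 (not isolated)
Conditions: n-BuLi (2.2 equiv), THF, −78 → −20 °C; CH2O (gas, from cracked paraformaldehyde), −78 °C; Me3SiCl, Et3N, −78 → 0 °C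
Reagents that add atoms: formaldehyde, C=O; chlorotrimethylsilane, C[Si](C)(C)Cl
Why: β-Oxido carbenoid one-carbon ring expansion (Nozaki type): Br/Li exchange gives 7, whose alkoxide drives a 1,2-shift of the more substituted quaternary carbon (retention; 2-methylcycloalkanones likewise give 3-methyl homologues) with loss of LiBr to give only enolate 8, which adds formaldehyde (aldol) axially on the convex β-face, the α-face being screened by the axial ring-A methylene of the cis-decalin, to set the 1S centre, and silylation of 9 blocks retro-aldol and epimerisation.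

**Step 5**
Reactants: 10 (1S,4aS,8aS)-6-{[tert-butyl(dimethyl)silyl]oxy}-5,5,8a-trimethyl-1-{[(trimethylsilyl)oxy]methyl}-3,4,4a,5,8,8a-hexahydronaphthalen-2(1H)-one
Product: 12 [(1S,4aS,8aS)-6-{[tert-butyl(dimethyl)silyl]oxy}-5,5,8a-trimethyl-2-methylidene-1,2,3,4,4a,5,8,8a-octahydronaphthalen-1-yl]methanol, via methylidene trimethylsilyl ether 11 (not isolated)
Conditions: Cp2TiMe2 (3 equiv), toluene/THF, 65 °C, dark; then K2CO3 (cat.), MeOH, 0 °C
Reagents that add atoms: dimethyltitanocene, C[Ti](C)(C1C=CC=C1)C1C=CC=C1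
Why: Petasis methylenation uses a non-basic titanium carbene, so the epimerisable β-oxygenated centre next to the ketone survives, and brief methanolysis removes only the primary trimethylsilyl ether.

**Step 6**
Reactants: 13 benzene-1,3-diol (resorcinol)
Product: 15 2,4-dihydroxybenzaldehyde, via aryl iminium chloride 14 (not isolated)
Conditions: POCl3, DMF, MeCN, 0 °C → rt; then H2O, 50 °C
Reagents that add atoms: N,N-dimethylformamide, CN(C)C=O; water, O
Why: Vilsmeier–Haack formylation occurs para to one hydroxyl and ortho to the other, and the iminium salt is hydrolysed on work-up.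

**Step 7**
Reactants: 15 2,4-dihydroxybenzaldehyde
Product: 16 3,5-dibromo-2,4-dihydroxybenzaldehyde
Conditions: Br2 (2.05 equiv), AcOH, rt
Reagents that add atoms: bromine, BrBr
Why: Electrophilic aromatic bromination takes the two positions activated by both hydroxyls (C-3 and C-5), while C-6 is deactivated by the formyl group.

**Step 8**
Reactants: 16 3,5-dibromo-2,4-dihydroxybenzaldehyde
Product: 17 2,4-dihydroxy-3,5-dimethoxybenzaldehyde
Conditions: NaOMe (excess), CuCl (20 mol%), DMF/MeOH, 110 °C; then aq. HCl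
Reagents that add atoms: sodium methoxide, C[O-].[Na+]
Why: Copper-catalysed Ullmann-type methoxylation of both aryl bromides, the reaction that turns bromovanillin into syringaldehyde, is run before any lactone is present.

**Step 9**
Reactants: 17 2,4-dihydroxy-3,5-dimethoxybenzaldehyde
Product: 19 7-hydroxy-6,8-dimethoxy-2H-chromen-2-one (isofraxidin), via cinnamate ester 18 (not isolated)
Conditions: Ph3P=CHCO2Et, N,N-diethylaniline, reflux
Reagents that add atoms: ethyl (triphenylphosphoranylidene)acetate, CCOC(=O)C=P(c1ccccc1)(c1ccccc1)c1ccccc1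
Why: Wittig olefination with the stabilised ylide gives the E-cinnamate, which at reflux isomerises and lactonises onto the ortho hydroxyl (standard coumarin synthesis), leaving the 7-hydroxyl free.

**Step 10**
Reactants: 12 [(1S,4aS,8aS)-6-{[tert-butyl(dimethyl)silyl]oxy}-5,5,8a-trimethyl-2-methylidene-1,2,3,4,4a,5,8,8a-octahydronaphthalen-1-yl]methanol; 19 7-hydroxy-6,8-dimethoxy-2H-chromen-2-one
Product: 20 7-{[(1S,4aS,8aS)-6-{[tert-butyl(dimethyl)silyl]oxy}-5,5,8a-trimethyl-2-methylidene-1,2,3,4,4a,5,8,8a-octahydronaphthalen-1-yl]methoxy}-6,8-dimethoxy-2H-chromen-2-one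
Conditions: PPh3, DIAD, toluene/THF, 0 °C → rt
Reagents that add atoms: none
Why: Mitsunobu etherification: the acidic phenol (pKa about 8) protonates the betaine and its phenoxide displaces the oxyphosphonium at the primary CH2 (SN2, no stereocentre touched), as for albicanol-type alcohols with 7-hydroxycoumarins, while the silyl enol ether and alkenes are inert.

**Step 11**
Reactants: 20 7-{[(1S,4aS,8aS)-6-{[tert-butyl(dimethyl)silyl]oxy}-5,5,8a-trimethyl-2-methylidene-1,2,3,4,4a,5,8,8a-octahydronaphthalen-1-yl]methoxy}-6,8-dimethoxy-2H-chromen-2-one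
Product: 21 7-{[(1S,4aS,7R,8aS)-7-(acetyloxy)-5,5,8a-trimethyl-2-methylidene-6-oxodecahydronaphthalen-1-yl]methoxy}-6,8-dimethoxy-2H-chromen-2-one
Conditions: Pb(OAc)4 (1.1 equiv), CH2Cl2, −20 → 0 °C
Reagents that add atoms: lead tetraacetate, CC(=O)O[Pb](OC(C)=O)(OC(C)=O)OC(C)=O
Why: Lead tetraacetate oxidation of a silyl enol ether to an α-acetoxy ketone (Rubottom type): the regiodefined enol ether is attacked at C-7 from the face opposite the axial C-8a and C-5 methyl groups to give the equatorial 7R acetate, which is also the expected thermodynamic epimer, and the alkenes, aryl ethers and lactone do not react at this temperature.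

**Compound list**
1 | 4-methylpent-1-en-3-one | C=CC(=O)C(C)C | starting material
2 | tert-butyl(dimethyl)[(4-methylpenta-1,3-dien-3-yl)oxy]silane | C=CC(O[Si](C)(C)C(C)(C)C)=C(C)C | intermediate
3 | 2-methylcyclopent-2-en-1-one | CC1=CCCC1=O | starting material
4 | 4-[(1S)-3-{[tert-butyl(dimethyl)silyl]oxy}-2-methylcyclopent-2-en-1-yl]-4-methylpent-1-en-3-one (in-flask species) | C=CC(=O)C(C)(C)[C@H]1CCC(O[Si](C)(C)C(C)(C)C)=C1C | intermediate
5 | (3aR,7aS)-5-{[tert-butyl(dimethyl)silyl]oxy}-4,4,7a-trimethyl-2,3,3a,4,7,7a-hexahydro-1H-inden-1-one | C[C@]12CC=C(O[Si](C)(C)C(C)(C)C)C(C)(C)[C@H]1CCC2=O | intermediate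
6 | (3aR,7aS)-5-{[tert-butyl(dimethyl)silyl]oxy}-1-(dibromomethyl)-4,4,7a-trimethyl-2,3,3a,4,7,7a-hexahydro-1H-inden-1-ol (C-1 epimers) | C[C@]12CC=C(O[Si](C)(C)C(C)(C)C)C(C)(C)[C@H]1CCC2(O)C(Br)Br | intermediate
7 | lithium (3aR,7aS)-1-[bromo(lithio)methyl]-5-{[tert-butyl(dimethyl)silyl]oxy}-4,4,7a-trimethyl-2,3,3a,4,7,7a-hexahydro-1H-inden-1-olate (in-flask species) | C[C@]12CC=C(O[Si](C)(C)C(C)(C)C)C(C)(C)[C@H]1CCC2(O[Li])C([Li])Br | intermediate
8 | lithium (4aS,8aS)-6-{[tert-butyl(dimethyl)silyl]oxy}-5,5,8a-trimethyl-3,4,4a,5,8,8a-hexahydronaphthalen-2-olate (in-flask species) | C[C@]12CC=C(O[Si](C)(C)C(C)(C)C)C(C)(C)[C@H]1CCC(O[Li])=C2 | intermediate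
9 | lithium [(1S,4aS,8aS)-6-{[tert-butyl(dimethyl)silyl]oxy}-5,5,8a-trimethyl-2-oxo-1,2,3,4,4a,5,8,8a-octahydronaphthalen-1-yl]methanolate (in-flask species) | O=C1CC[C@@H]2C(C)(C)C(O[Si](C)(C)C(C)(C)C)=CC[C@]2(C)[C@H]1CO[Li] | intermediate
10 | (1S,4aS,8aS)-6-{[tert-butyl(dimethyl)silyl]oxy}-5,5,8a-trimethyl-1-{[(trimethylsilyl)oxy]methyl}-3,4,4a,5,8,8a-hexahydronaphthalen-2(1H)-one | O=C1CC[C@@H]2C(C)(C)C(O[Si](C)(C)C(C)(C)C)=CC[C@]2(C)[C@H]1CO[Si](C)(C)C | intermediate
11 | tert-butyl(dimethyl){[(4aS,5S,8aS)-1,1,4a-trimethyl-6-methylidene-5-{[(trimethylsilyl)oxy]methyl}-1,4,4a,5,6,7,8,8a-octahydronaphthalen-2-yl]oxy}silane (in-flask species) | C=C1CC[C@@H]2C(C)(C)C(O[Si](C)(C)C(C)(C)C)=CC[C@]2(C)[C@H]1CO[Si](C)(C)C | intermediate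
12 | [(1S,4aS,8aS)-6-{[tert-butyl(dimethyl)silyl]oxy}-5,5,8a-trimethyl-2-methylidene-1,2,3,4,4a,5,8,8a-octahydronaphthalen-1-yl]methanol | C=C1CC[C@@H]2C(C)(C)C(O[Si](C)(C)C(C)(C)C)=CC[C@]2(C)[C@H]1CO | intermediate
13 | benzene-1,3-diol (resorcinol) | Oc1cccc(O)c1 | starting material
14 | N-[(2,4-dihydroxyphenyl)methylidene]-N-methylmethanaminium chloride (in-flask species) | C[N+](C)=Cc1ccc(O)cc1O.[Cl-] | intermediate
15 | 2,4-dihydroxybenzaldehyde | O=Cc1ccc(O)cc1O | intermediate
16 | 3,5-dibromo-2,4-dihydroxybenzaldehyde | O=Cc1cc(Br)c(O)c(Br)c1O | intermediate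
17 | 2,4-dihydroxy-3,5-dimethoxybenzaldehyde | O=Cc1cc(OC)c(O)c(OC)c1O | intermediate
18 | ethyl (2E)-3-(2,4-dihydroxy-3,5-dimethoxyphenyl)prop-2-enoate (in-flask species) | CCOC(=O)/C=C/c1cc(OC)c(O)c(OC)c1O | intermediate
19 | 7-hydroxy-6,8-dimethoxy-2H-chromen-2-one (isofraxidin) | COc1cc2ccc(=O)oc2c(OC)c1O | intermediate
20 | 7-{[(1S,4aS,8aS)-6-{[tert-butyl(dimethyl)silyl]oxy}-5,5,8a-trimethyl-2-methylidene-1,2,3,4,4a,5,8,8a-octahydronaphthalen-1-yl]methoxy}-6,8-dimethoxy-2H-chromen-2-one | C=C1CC[C@@H]2C(C)(C)C(O[Si](C)(C)C(C)(C)C)=CC[C@]2(C)[C@H]1COc1c(OC)cc2ccc(=O)oc2c1OC | intermediate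
21 | 7-{[(1S,4aS,7R,8aS)-7-(acetyloxy)-5,5,8a-trimethyl-2-methylidene-6-oxodecahydronaphthalen-1-yl]methoxy}-6,8-dimethoxy-2H-chromen-2-one (CNP0183157.2) | C=C1CC[C@@H]2C(C)(C)C(=O)[C@H](OC(C)=O)C[C@]2(C)[C@H]1COc1c(OC)cc2ccc(=O)oc2c1OC | target

**Totals**
Total step count: 11. Longest linear sequence: 7 (steps 1, 2, 3, 4, 5, 10, 11).

**Steps most likely to fail, with fallbacks**

Step 2 (the proposed new annulation; reactivity of the hindered partners and enantiocontrol are both untested). The fallback sets out from 2 and 3. The same stepwise formal Diels–Alder reaction is run racemically with the mixed Lewis acid AlBr3/AlMe3 (about 10:1, toluene/CH2Cl2, −5 °C), a known reaction type for hindered silyloxydienes and 2-methylcycloalkenones. This gives 5 together with its mirror image, (3aS,7aR)-5-{[tert-butyl(dimethyl)silyl]oxy}-4,4,7a-trimethyl-2,3,3a,4,7,7a-hexahydro-1H-inden-1-one F1. The two are separated by preparative chromatography on a chiral stationary phase, and the route is rejoined at 5.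

Step 4 (the ring-A-side methylene could migrate instead of the quaternary carbon, or formaldehyde capture could be unclean). The fallback sets out from 5 and uses an epoxide semipinacol in place of the carbenoid.
- Vinylmagnesium bromide/CeCl3 (THF, −78 °C) gives the tertiary allylic alcohol (3aR,7aS)-5-{[tert-butyl(dimethyl)silyl]oxy}-1-ethenyl-4,4,7a-trimethyl-2,3,3a,4,7,7a-hexahydro-1H-inden-1-ol F2.
- Hydroxyl-directed epoxidation with VO(acac)2/t-BuOOH gives the epoxy alcohol (3aR,7aS)-5-{[tert-butyl(dimethyl)silyl]oxy}-4,4,7a-trimethyl-1-[(2R)-oxiran-2-yl]-2,3,3a,4,7,7a-hexahydro-1H-inden-1-ol F3. The diastereomer with the R oxirane carbon is the one needed and is separated if a mixture forms.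
- Silylation (Me3SiOTf, 2,6-lutidine) gives its trimethylsilyl ether, tert-butyl(dimethyl){[(3aR,7aS)-3,3,7a-trimethyl-1-[(2R)-oxiran-2-yl]-1-[(trimethylsilyl)oxy]-2,3,3a,4,7,7a-hexahydro-1H-inden-5-yl]oxy}silane... more simply the epoxy silyl ether F4.
- Methylaluminium bis(4-bromo-2,6-di-tert-butylphenoxide) (CH2Cl2, −78 °C) triggers the known epoxy silyl ether rearrangement: 1,2-shift of the quaternary carbon to the oxirane CH with inversion, and silyl transfer to the primary oxygen. This gives 10 directly, where the route is rejoined.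

Step 10 (Mitsunobu between a β-branched primary alcohol and a di-ortho-substituted phenol; elimination to the diene may compete). The fallback sets out from 12. MsCl/Et3N (CH2Cl2, 0 °C) gives the mesylate [(1S,4aS,8aS)-6-{[tert-butyl(dimethyl)silyl]oxy}-5,5,8a-trimethyl-2-methylidene-1,2,3,4,4a,5,8,8a-octahydronaphthalen-1-yl]methyl methanesulfonate F5. This is displaced by the caesium salt of 19 (Cs2CO3, DMF, 60 °C) to give 20, where the route is rejoined.

**Further compounds**
F1 | step 2 | (3aS,7aR)-5-{[tert-butyl(dimethyl)silyl]oxy}-4,4,7a-trimethyl-2,3,3a,4,7,7a-hexahydro-1H-inden-1-one | C[C@@]12CC=C(O[Si](C)(C)C(C)(C)C)C(C)(C)[C@@H]1CCC2=O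
F2 | step 4 | (3aR,7aS)-5-{[tert-butyl(dimethyl)silyl]oxy}-1-ethenyl-4,4,7a-trimethyl-2,3,3a,4,7,7a-hexahydro-1H-inden-1-ol (C-1 epimers) | C[C@]12CC=C(O[Si](C)(C)C(C)(C)C)C(C)(C)[C@H]1CCC2(O)C=C
F3 | step 4 | (3aR,7aS)-5-{[tert-butyl(dimethyl)silyl]oxy}-4,4,7a-trimethyl-1-[(2R)-oxiran-2-yl]-2,3,3a,4,7,7a-hexahydro-1H-inden-1-ol | C[C@]12CC=C(O[Si](C)(C)C(C)(C)C)C(C)(C)[C@H]1CCC2(O)[C@H]1CO1
F4 | step 4 | trimethylsilyl ether of F3 (epoxy silyl ether) | C[C@]12CC=C(O[Si](C)(C)C(C)(C)C)C(C)(C)[C@H]1CCC2(O[Si](C)(C)C)[C@H]1CO1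
F5 | step 10 | [(1S,4aS,8aS)-6-{[tert-butyl(dimethyl)silyl]oxy}-5,5,8a-trimethyl-2-methylidene-1,2,3,4,4a,5,8,8a-octahydronaphthalen-1-yl]methyl methanesulfonate | C=C1CC[C@@H]2C(C)(C)C(O[Si](C)(C)C(C)(C)C)=CC[C@]2(C)[C@H]1COS(C)(=O)=O
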